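Ring A (the 2,2-dimethylcyclohexanone) is disconnected between its methylidene-bearing carbon C4 and the stereogenic methine C3. The exocyclic methylene on C4, C3 and the first two side-chain carbons on C3 together are the 1,4-diene retron of an Alder-ene reaction. An enantioselective palladium hydride catalysed cycloisomerization of an acyclic 1,7-enyne, (E)-6,6-dimethylnon-7-en-1-yn-5-one, therefore closes ring A, sets the only stereocenter and delivers both the methylidene group and a vinyl handle in a single isomerization with no by-product. The vinyl group is then grown into the side chain by hydroboration and Suzuki coupling, and the coumarin is attached last by Mitsunobu etherification.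

Key step: step 4

Remark: ring A is numbered C1 (carbonyl), C2 (gem-dimethyl), C3 (stereogenic methine, R) and C4 (methylidene carbon); the sense of induction of a chiral bisphosphine in step 4 cannot be predicted with certainty, so BINAP there stands for the antipode that leads to the R product.

Step 1
Reactants: 1 (E)-2-methylpent-2-enoic acid
Product: 3 (E)-2,2-dimethylpent-3-enoic acid, via dilithium dienediolate 2 (not isolated)
Conditions: LiN(i-Pr)2 (2.2 equiv), THF/DMPU, −78 to 0 °C; MeI, −78 °C to rt; aq. HCl work-up
Reagents that add atoms: iodomethane, CI
Why: Deconjugative α-alkylation of a dienediolate: the base removes the carboxylic and a γ-hydrogen, the dianion is methylated at the α-carbon, and allylic 1,3-strain with the α-methyl group during γ-deprotonation should place the terminal methyl outward so that the new 3,4-alkene is E; no stereocenter is formed.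

Step 2
Reactants: 3 (E)-2,2-dimethylpent-3-enoic acid
Product: 5 (E)-3,3-dimethylhex-4-en-2-one, via dilithium gem-diolate 4 (not isolated)
Conditions: MeLi (2.2 equiv), Et2O, 0 °C to rt; inverse quench into cold aq. HCl
Reagents that add atoms: methyllithium, [Li]C
Why: Addition of an organolithium to a lithium carboxylate (carboxylic acid to methyl ketone): the dilithium gem-diolate is stable until hydrolysis, so the ketone appears only on quenching and over-addition is avoided, while the β,γ-alkene cannot move into conjugation because the α-carbon is quaternary.

Step 3
Reactants: 5 (E)-3,3-dimethylhex-4-en-2-one; 6 3-bromoprop-1-yne (propargyl bromide)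
Product: 8 (E)-6,6-dimethylnon-7-en-1-yn-5-one, via lithium enolate 7 (not isolated)
Conditions: LiN(i-Pr)2 (1.05 equiv), THF, −78 °C; then 6 (1.1 equiv), DMPU, −78 to 0 °C
Reagents that add atoms: none
Why: Kinetic enolate alkylation: the ketone has α-hydrogens only on its methyl group, so a single enolate forms and attacks the propargylic bromide by SN2 to install the but-3-ynyl arm, the terminal alkyne being too weakly acidic to quench the enolate.

Step 4
Reactants: 8 (E)-6,6-dimethylnon-7-en-1-yn-5-one
Product: 9 (R)-3-ethenyl-2,2-dimethyl-4-methylidenecyclohexan-1-one
Conditions: Pd2(dba)3·CHCl3 (2.5 mol %), BINAP (6 mol %), AcOH (20 mol %), benzene, 50 °C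
Reagents that add atoms: none
Why: Zerovalent palladium and acetic acid give a hydridopalladium acetate that adds across the terminal alkyne with palladium on the internal carbon; the alkenylpalladium inserts the E-propenyl alkene, and β-hydride elimination toward the methyl group releases the 1,4-diene and returns the hydride. The closest known reaction type is the palladium-catalysed Alder-ene cycloisomerization of 1,6- and 1,7-enynes, including its enantioselective variants with chiral bisphosphines. Ring A closes in the 6-exo-trig mode, favoured over 7-endo by ring size and by the Thorpe–Ingold effect of the gem-dimethyl group that adjoins the alkene. The stereocenter at C3 is set in the migratory insertion, where the C2-symmetric bisphosphine on palladium selects one face of the propenyl group. The step needs hydride elimination toward the methyl group and not toward the new ring methine, which the three freely rotating methyl hydrogens and the absence of an allylic heteroatom should secure, and it needs the doubly allylic methine of the product to survive, for which the weak acid and moderate temperature are chosen. The quaternary carbon between ketone and alkene rules out conjugation of the product, and the phosphine-bound hydride is a poor π-acid, which should hold back furan formation from the γ,δ-alkynyl ketone.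

Step 5
Reactants: 9 (R)-3-ethenyl-2,2-dimethyl-4-methylidenecyclohexan-1-one
Product: 10 (R)-2,2-dimethyl-4-methylidene-3-[2-(4,4,5,5-tetramethyl-1,3,2-dioxaborolan-2-yl)ethyl]cyclohexan-1-one
Conditions: [Ir(cod)Cl]2 (1.5 mol %), dppm (3 mol %), pinacolborane (1.05 equiv), CH2Cl2, rt
Reagents that add atoms: pinacolborane, CC1(C)OBOC1(C)C
Why: Metal-catalysed anti-Markovnikov hydroboration: the iridium–diphosphine catalyst should strongly favour the monosubstituted vinyl group over the 1,1-disubstituted methylidene and leave the hindered ketone untouched by the mild pinacolborane, placing boron on the terminal carbon without disturbing the stereocenter.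

Step 6
Reactants: 11 but-2-yn-1-ol
Product: 13 (E)-3-iodobut-2-en-1-ol, via alkenylzirconocene chloride 12 (not isolated)
Conditions: Cp2Zr(H)Cl (2.3 equiv), THF, 0 °C to rt; then I2, −78 to 0 °C; aq. HCl work-up
Reagents that add atoms: iodine, II
Why: Hydrozirconation–iodination: one equivalent of the hydride is consumed by the hydroxyl group, the second adds syn across the alkyne with zirconium on the less hindered carbon remote from oxygen, and iodinolysis of the carbon–zirconium bond with retention should give the E alkenyl iodide.

Step 7
Reactants: 10 (R)-2,2-dimethyl-4-methylidene-3-[2-(4,4,5,5-tetramethyl-1,3,2-dioxaborolan-2-yl)ethyl]cyclohexan-1-one; 13 (E)-3-iodobut-2-en-1-ol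
Product: 14 (R)-3-[(E)-5-hydroxy-3-methylpent-3-en-1-yl]-2,2-dimethyl-4-methylidenecyclohexan-1-one
Conditions: Pd(OAc)2 (5 mol %), RuPhos (10 mol %), K3PO4 (3 equiv), toluene/H2O (10:1), 80 °C
Reagents that add atoms: none
Why: B-alkyl Suzuki–Miyaura coupling: oxidative addition of the alkenyl iodide and reductive elimination retain the E geometry, the electron-rich bulky biarylphosphine with aqueous phosphate should speed transmetalation of the primary alkylboronate past β-hydride elimination, and the ketone, the free hydroxyl group and the stereocenter are not involved.

Step 8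
Reactants: 15 1-(2-hydroxy-6-methylphenyl)ethan-1-one
Product: 17 4-hydroxy-5-methyl-2H-chromen-2-one, via β-keto ester 16 (not isolated)
Conditions: NaH (3 equiv), diethyl carbonate, toluene, 110 °C; aq. HCl work-up
Reagents that add atoms: diethyl carbonate, CCOC(=O)OCC
Why: Claisen-type C-acylation of the ketone enolate by the carbonate followed by lactonization of the phenoxide onto the new ester (the standard 4-hydroxycoumarin synthesis), driven by formation of the stabilized coumarin enolate.

Step 9
Reactants: 14 (R)-3-[(E)-5-hydroxy-3-methylpent-3-en-1-yl]-2,2-dimethyl-4-methylidenecyclohexan-1-one; 17 4-hydroxy-5-methyl-2H-chromen-2-one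
Product: 18 4-{[(2E)-5-[(1R)-2,2-dimethyl-6-methylidene-3-oxocyclohexyl]-3-methylpent-2-en-1-yl]oxy}-5-methyl-2H-chromen-2-one (target)
Conditions: PPh3 (1.3 equiv), diisopropyl azodicarboxylate (1.3 equiv), THF, 0 °C to rt
Reagents that add atoms: none
Why: Mitsunobu etherification: the acidic enolic hydroxyl of the 4-hydroxycoumarin is a suitable pronucleophile and its oxygen should displace the primary allylic oxyphosphonium by SN2 without allylic transposition, the ketone, both alkenes and the remote stereocenter being inert to the neutral conditions.

Compound list
1 | (E)-2-methylpent-2-enoic acid | CC/C=C(\C)C(=O)O | starting material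
2 | dilithium (E)-2-methylpenta-1,3-diene-1,1-diolate | [Li+].[Li+].C/C=C/C(C)=C([O-])[O-] | intermediate
3 | (E)-2,2-dimethylpent-3-enoic acid | C/C=C/C(C)(C)C(=O)O | intermediate
4 | dilithium (E)-3,3-dimethylhex-4-ene-2,2-diolate | [Li+].[Li+].C/C=C/C(C)(C)C(C)([O-])[O-] | intermediate
5 | (E)-3,3-dimethylhex-4-en-2-one | C/C=C/C(C)(C)C(C)=O | intermediate
6 | 3-bromoprop-1-yne (propargyl bromide) | C#CCBr | starting material
7 | lithium (E)-3,3-dimethylhexa-1,4-dien-2-olate | [Li+].C/C=C/C(C)(C)C(=C)[O-] | intermediate
8 | (E)-6,6-dimethylnon-7-en-1-yn-5-one | C#CCCC(=O)C(C)(C)/C=C/C | intermediate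
9 | (R)-3-ethenyl-2,2-dimethyl-4-methylidenecyclohexan-1-one | C=C1CCC(=O)C(C)(C)[C@@H]1C=C | intermediate
10 | (R)-2,2-dimethyl-4-methylidene-3-[2-(4,4,5,5-tetramethyl-1,3,2-dioxaborolan-2-yl)ethyl]cyclohexan-1-one | C=C1CCC(=O)C(C)(C)[C@@H]1CCB2OC(C)(C)C(C)(C)O2 | intermediate
11 | but-2-yn-1-ol | CC#CCO | starting material
12 | (E)-alkenylzirconocene chloride of but-2-yn-1-ol, oxygen bound to a second zirconocene chloride | C/C(=C\CO[Zr](Cl)(C1C=CC=C1)C1C=CC=C1)[Zr](Cl)(C1C=CC=C1)C1C=CC=C1 | intermediate
13 | (E)-3-iodobut-2-en-1-ol | C/C(I)=C\CO | intermediate
14 | (R)-3-[(E)-5-hydroxy-3-methylpent-3-en-1-yl]-2,2-dimethyl-4-methylidenecyclohexan-1-one | C=C1CCC(=O)C(C)(C)[C@@H]1CC/C(C)=C/CO | intermediate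
15 | 1-(2-hydroxy-6-methylphenyl)ethan-1-one | CC(=O)c1c(C)cccc1O | starting material
16 | ethyl 3-(2-hydroxy-6-methylphenyl)-3-oxopropanoate (present as its sodium salt) | CCOC(=O)CC(=O)c1c(C)cccc1O | intermediate
17 | 4-hydroxy-5-methyl-2H-chromen-2-one | Cc1cccc2oc(=O)cc(O)c12 | intermediate
18 | 4-{[(2E)-5-[(1R)-2,2-dimethyl-6-methylidene-3-oxocyclohexyl]-3-methylpent-2-en-1-yl]oxy}-5-methyl-2H-chromen-2-one | C=C1CCC(=O)C(C)(C)[C@@H]1CC/C(C)=C/COc1cc(=O)oc2cccc(C)c12 | target

Total step count: 9. Longest linear sequence: 7 steps (steps 1, 2, 3, 4, 5, 7 and 9).

Steps most likely to fail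

Step 4 (key step). The migratory insertion may discriminate the two alkene faces poorly, or the γ,δ-alkynyl ketone may be diverted by alkyne oligomerization or furan formation before the hydride adds. The fallback is an asymmetric intramolecular Mizoroki–Heck reaction that enters the same ring closure from an alkenyl halide instead of the alkyne. It sets out from ketone 5: lithium enolate 7 is alkylated with 2,3-dibromopropene (THF, −78 to 0 °C) to give (E)-2-bromo-6,6-dimethylnona-1,7-dien-5-one F1. Cyclization of this bromide with Pd(OAc)2, (R)-BINAP and Ag3PO4 in DMF at 80 °C should proceed through a cationic alkenylpalladium–bisphosphine complex, because silver removes the bromide. That pathway is the best-precedented one for enantioselective six-membered ring closure. 6-Exo-trig insertion and β-hydride elimination toward the methyl group bring the route back at ketone 9.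

Step 7. Transmetalation of the primary alkyl pinacol boronate may be slow, so that protodeboronation or β-hydride elimination with alkene migration outruns the coupling. The fallback replaces the boron coupling by a reductive cross-electrophile coupling and sets out from boronate 10. Oxidation with NaBO3·4H2O in THF/H2O should give (R)-3-(2-hydroxyethyl)-2,2-dimethyl-4-methylidenecyclohexan-1-one F2. Appel bromination (CBr4, PPh3, CH2Cl2, 0 °C) then gives (R)-3-(2-bromoethyl)-2,2-dimethyl-4-methylidenecyclohexan-1-one F3. Nickel-catalysed coupling of this bromide with iodide 13 (NiBr2·glyme, 4,4'-di-tert-butyl-2,2'-bipyridine, Mn powder, NaI, DMA, rt) tolerates the ketone and the free hydroxyl group and retains the alkene geometry, returning to alcohol 14.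

Step 9. The coumarin is ambident and may be alkylated at the lactone carbonyl oxygen (giving a 2-alkoxychromone) or at C-3, and the activated allylic alcohol may eliminate. The fallback reverses the polarity of the ether formation and sets out from coumarin 17 and alcohol 14. Heating 17 in POCl3 should give 4-chloro-5-methyl-2H-chromen-2-one F4. Alcohol 14 is deprotonated with NaH in THF at 0 °C to its sodium alkoxide F5, which displaces chloride from the chlorocoumarin by addition–elimination at C-4. This can only deliver the 4-alkoxycoumarin and returns at target 18.

Further compounds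
F1 | step 4 | (E)-2-bromo-6,6-dimethylnona-1,7-dien-5-one | C=C(Br)CCC(=O)C(C)(C)/C=C/C
F2 | step 7 | (R)-3-(2-hydroxyethyl)-2,2-dimethyl-4-methylidenecyclohexan-1-one | C=C1CCC(=O)C(C)(C)[C@@H]1CCO
F3 | step 7 | (R)-3-(2-bromoethyl)-2,2-dimethyl-4-methylidenecyclohexan-1-one | C=C1CCC(=O)C(C)(C)[C@@H]1CCBr
F4 | step 9 | 4-chloro-5-methyl-2H-chromen-2-one | Cc1cccc2oc(=O)cc(Cl)c12
F5 | step 9 | sodium (R,E)-5-(2,2-dimethyl-6-methylidene-3-oxocyclohexyl)-3-methylpent-2-en-1-olate | [Na+].C=C1CCC(=O)C(C)(C)[C@@H]1CC/C(C)=C/C[O-]
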